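## Structural features

The target is a furanoheliangolide. Its ten-membered carbocycle (C1–C10, germacrane numbering) is bridged by an oxygen between C3 and C10, so that C1(=O), C2=C3, the oxygen and C10 form a 3(2H)-furanone. A trans-fused α-methylene-γ-butyrolactone (C6, C7, C11, C12, O; exocyclic C11=C13) sits on C6/C7. The Z C4=C5 alkene carries the C15 hydroxymethyl group, joins the lactone carbinol C6 to the furanone and is cross-conjugated with it. Five contiguous stereocentres run from C6 to C10 (6R, 7S, 8S, 9R, 10S). C8 and C9 form a threo diol esterified as methacrylate (O8) and angelate (O9), and C10 is quaternary (C14 methyl, ring oxygen, C1, C9). The fragile groups are the α-methylene lactone and the methacrylate (Michael acceptors), the angelate (Z to E isomerization), the allylic C6–O bond and the vicinal diester (acyl migration). The real difficulty lies in the strained, oxygen-bridged ring with its trisubstituted Z alkene, in the C6–C10 stereo array, in telling O8 from O9, and in building quaternary C10 beside an electrophilic lactone. The key step exploits that the lactone oxygen is bound to allylic C6. The ring (C6, C7, C11, C12, O) is therefore a ring-expanded isomer of a cyclopropane C6–C7–C11 that bears two carboxyls on C11 and a vinyl group on C6. C7–C10 map onto the four carbons of L-tartaric acid.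

## Logic of the disconnections

30 to 29: only the O15–Si bond is cut. Keeping the primary allylic hydroxyl masked to the end lets O8 and O9 be acylated one after the other. The forward step must cleave Si–O without base, because three enoates are present.

29 to 28: the acyl C–O bond at O8 is cut. The methacrylate goes on after ring closure because its 1,1-disubstituted alkene would otherwise compete in the metathesis. The forward acylation must outrun migration of the neighbouring O9 ester.

28 to 27 to 26: the O8–Si bond is a temporary mask; the real cut is C4=C5. It is the one ring bond without a stereocentre, and the bridged ring tolerates only the Z geometry. The bicycle becomes a chain carrying two five-membered rings and two terminal alkenes. The forward step must form a trisubstituted alkene from an electron-poor 1,1-disubstituted partner in a medium ring.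

26 to 23 and 24: the acyl C–O bond at O9 is cut. The hindered ester is made on the open chain, where O9 is more accessible. The forward step must not isomerize the Z alkene of 24.

23 to 22 to 21: the O8–Si bond and then the two acetal C–O bonds are cut. The diol returns to the cyclic acetal that ties C8 and C9 to the chiral pool. The forward sequence needs a regioselective silylation of O8 next to O9.

21 to 19 (through 20): the furanone O–C3 bond is cut and the C1 oxygen is traced to water. The heterocycle becomes a linear 4-hydroxy-2-ynone. The forward step needs regioselective hydration at C1 and must leave the propargylic C10–O bond intact.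

19 to 14 and 17 (through 18), and 17 to 16 to 15: the C2–C3 bond is cut. One coupling then brings in C3, C4, C15 and the metathesis alkene as a three-carbon acyl unit. The forward coupling must tolerate a free tertiary alcohol and the methylene lactone.

14 to 13: C11=C13 is traced back to C11–CO2H, the carboxyl that the key step leaves behind. A one-carbon electrophile and loss of carbon dioxide are all that is needed. The demand is a methylenation that works on the free acid.

13 to 12 to 11: the C10–C1 bond and then the C10–C14 bond are cut, returning C10 to the acyl level. The quaternary centre is built from O9 by chelation. The forward steps must leave the lactone alone, which the C11 carboxyl makes possible.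

11 to 10: the O–C6 bond is cut and the C6–C11 bond is restored. Lactone and stereocentre C6 are exchanged for a cyclopropane whose C6 configuration is irrelevant. The forward step must close at the internal allyl carbon and deliver the trans ring.

10 to 9: the two ester O–allyl bonds are restored, so that the diacid is only exposed when it is needed.

9 to 6 and 8, and 8 to 7: the C6–C7 and C6–C11 bonds are cut. The cyclopropane falls apart into an electron-poor alkene and a three-carbon ylide. The forward step must set C7 from the adjacent C8.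

6 to 4 and 5: the C7=C11 bond is cut, giving an aldehyde and an active methylene compound.

4 to 3 to 2 to 1: only oxidation levels and the amide change. The C2-symmetric 1 must be desymmetrized once.

## Other disconnections considered

Alternative 1: The cut is the C8–C9 bond. Both carbinols revert to aldehydes and the carbocycle opens to the seco-dialdehyde A1, in which the lactone half and the furanone half are joined only through the Z C4=C5 alkene. Forward, SmI2 (samarium diiodide, divalent samarium) would reduce both formyl groups to ketyls, and their coupling would form C8–C9, both carbinol centres and the ring, giving diol A2.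
- In its favour: one step would create the ring, a skeletal C–C bond and two stereocentres. A1 can be assembled from two halves of similar size, so the plan is more convergent than the chosen one.
- Against it here: the threo diol with the right absolute sense would have to be induced by remote C7 and C10, whereas a samarium-bridged diketyl in a ring tends toward the cis diol. The C9 aldehyde and the C1 ketone both have an oxygen on the α-carbon C10, a pattern that divalent samarium is expected to cleave reductively. The α-methylene lactone cannot be present (A2 has a saturated C11), so the methylene must be added late to a base-sensitive intermediate. The C8 aldehyde of A1 has an acidic C7–H with the lactone oxygen β to it, which invites elimination.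
- Comparison: structurally, the alternative makes C8 and C9 under substrate control, while the chosen plan takes them from the chiral pool. Mechanistically, a kinetically controlled single-electron coupling sets two centres, while the chosen key step sets one centre under thermodynamic control. In step economy the alternative's key step is the better one. The two plans are equal in that both must still tell O8 from O9.

Alternative 2: The cut is the C4=C5 double bond, leading to diene A3 with a vinyl group on C6 and a methylidene on C4. Forward, the second-generation Hoveyda–Grubbs catalyst RuCl2(H2IMes)(=CH-C6H4-2-OiPr) would initiate at the vinyl group and close onto the 1,1-disubstituted alkene with loss of ethylene, giving the bicyclic core A4.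
- In its favour: the alkene is the only ring bond without a stereocentre, and the bridged ring accommodates only the Z isomer. The catalyst tolerates lactone, esters, silyl ethers and enone, and every stereocentre is already in place.
- Against it: a trisubstituted alkene must form from a hindered, electron-poor partner in a strained ring, with the α-methylene lactone as a possible competitor. As an organising idea it says nothing about the C6–C10 stereo array.
- Comparison: on the macrocyclization the two plans are equal, in fact identical. The chosen route closes the ring by this reaction in step 19 on 26, the tert-butyldiphenylsilyl analogue of A3, to give 27, the analogue of A4. A plan built around the metathesis could reach A3 by a shorter lactone synthesis, for instance a carbonyl allylation–lactonization that installs the α-methylene lactone directly. That would be better in step count, but C6 and C7 would then have to be controlled relative to C8 in that step. Mechanistically the metathesis creates no stereocentre, whereas the chosen key step creates C6.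

Alternative 3: The cut is the C3–C4 single bond between furanone and diene. It gives the seco compound A5, a 5-iodo-3(2H)-furanone at one end and a (Z)-alkenyl tributylstannane at C4 at the other, with both esters in place. Forward, Pd2(dba)3/AsPh3 (zerovalent palladium) would insert into the C3–I bond, the alkenyl group would transfer from tin with retention, and reductive elimination would form C3–C4 and the ring, giving A6, the C15 silyl ether of the target.
- In its favour: it is the latest possible ring closure, and both acyl groups are installed on an open chain. The alkene geometry is fixed in the stannane and the conditions are neutral.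
- Against it: a stereodefined trisubstituted alkenylstannane next to the allylic lactone carbinol is a problem of its own. Two sp2 carbons must meet across a strained ring, where protodestannylation can compete with slow transmetalation. Stoichiometric tin and an arsine are needed, and every fragile group is carried through the whole linear sequence.
- Comparison: in end-game economy the alternative is better (one step after ring closure against three, and no acylation on the ring). In control of the alkene geometry the two are equal. It is weaker in reagent toxicity and gives no answer to C6/C7 or to O8/O9. Like alternative 2, it forms no stereocentre and would have to be combined with a lactone construction such as the chosen one.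

Key step: step 8

Remarks on the chemistry:
- Atom numbers are germacrane numbers throughout.
- C8 (S) and C9 (R) of 30 have the configuration of (R,R)-tartaric acid (natural L), so 1 is the correct enantiomer and the cyclopropane and lactone structures need no stereochemical correction.
- C6 in 9 and 10 and C11 in 10–13 are epimer mixtures that converge in steps 8 and 11; their SMILES carry no descriptor there.
- C10 is carried as an N-methoxy-N-methylamide, so that the ketone can be made beside the lactone. O15 carries tert-butyldiphenylsilyl, so that it survives the acetal hydrolysis.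

## Route

Step 1
Reactants: 1 dimethyl (4R,5R)-2,2-dimethyl-1,3-dioxolane-4,5-dicarboxylate (dimethyl 2,3-O-isopropylidene-L-tartrate)
Product: 2 methyl (4R,5S)-5-(hydroxymethyl)-2,2-dimethyl-1,3-dioxolane-4-carboxylate
Conditions: NaBH4 (0.6 equiv), MeOH, 0 °C
Reagents that add atoms: none
Why: Borohydride reduction of an α-alkoxy-activated ester; with substoichiometric NaBH4 at 0 °C the C2-symmetric diester should stop largely at the mono-alcohol, because the hydroxy ester formed first is less electrophilic than 1. No stereocentre is touched.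

Step 2
Reactants: 2 methyl (4R,5S)-5-(hydroxymethyl)-2,2-dimethyl-1,3-dioxolane-4-carboxylate
Product: 3 (4R,5S)-5-(hydroxymethyl)-N-methoxy-N,2,2-trimethyl-1,3-dioxolane-4-carboxamide
Conditions: MeNH(OMe)·HCl, iPrMgCl, THF, −20 → 0 °C
Reagents that add atoms: N,O-dimethylhydroxylamine hydrochloride, CNOC.Cl
Why: Direct ester-to-Weinreb-amide exchange by the chloromagnesium amide; the free hydroxyl is only deprotonated. The amide survives every step to 11 and later stops cleanly at the ketone stage.

Step 3
Reactants: 3 (4R,5S)-5-(hydroxymethyl)-N-methoxy-N,2,2-trimethyl-1,3-dioxolane-4-carboxamide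
Product: 4 (4R,5R)-5-formyl-N-methoxy-N,2,2-trimethyl-1,3-dioxolane-4-carboxamide
Conditions: TEMPO (cat.), PhI(OAc)2, CH2Cl2, rt
Reagents that add atoms: none
Why: Nitroxyl-catalysed oxidation of a primary alcohol to the aldehyde under neutral, non-epimerizing conditions; the α-alkoxy aldehyde is used crude.

Step 4
Reactants: 4 (4R,5R)-5-formyl-N-methoxy-N,2,2-trimethyl-1,3-dioxolane-4-carboxamide; 5 diallyl malonate
Product: 6 diallyl 2-{[(4S,5R)-5-[methoxy(methyl)carbamoyl]-2,2-dimethyl-1,3-dioxolan-4-yl]methylidene}malonate
Conditions: piperidine (cat.), AcOH (cat.), 4 Å molecular sieves, CH2Cl2, rt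
Reagents that add atoms: none
Why: Knoevenagel condensation; only the aldehyde can condense, and the trans-dioxolane is the stable arrangement, so C8 should not drift. C11 carries two identical esters, so no alkene geometry arises.

Step 5
Reactants: 7 allyl bromide
Product: 8 1-allyltetrahydrothiophenium bromide
Conditions: tetrahydrothiophene, acetone, rt
Reagents that add atoms: tetrahydrothiophene, C1CCSC1
Why: SN2 S-alkylation of a thioether by an allylic bromide should give the crystalline sulfonium salt.

Step 6
Reactants: 6 diallyl 2-{[(4S,5R)-5-[methoxy(methyl)carbamoyl]-2,2-dimethyl-1,3-dioxolan-4-yl]methylidene}malonate; 8 1-allyltetrahydrothiophenium bromide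
Product: 9 diallyl (3R)-3-{(4S,5R)-5-[methoxy(methyl)carbamoyl]-2,2-dimethyl-1,3-dioxolan-4-yl}-2-vinylcyclopropane-1,1-dicarboxylate (both C2 epimers; C2 is C6 of the target)
Conditions: Cs2CO3, MeCN, 0 °C → rt
Reagents that add atoms: none
Why: Michael-initiated ring closure (sulfonium ylide cyclopropanation): the allylide carbon adds to C7 and the malonate anion displaces tetrahydrothiophene at C6 in a 3-exo-tet closure. C7 is set by the dioxolane: 1,3-allylic strain with the cis ester holds C8–H in the alkene plane, and the ylide is expected to enter on the face flanked by O8, away from the C9 branch, which gives the C7 configuration of the target. C6 forms as a mixture that step 8 erases.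

Step 7
Reactants: 9 diallyl (3R)-3-{(4S,5R)-5-[methoxy(methyl)carbamoyl]-2,2-dimethyl-1,3-dioxolan-4-yl}-2-vinylcyclopropane-1,1-dicarboxylate
Product: 10 (3R)-3-{(4S,5R)-5-[methoxy(methyl)carbamoyl]-2,2-dimethyl-1,3-dioxolan-4-yl}-2-vinylcyclopropane-1,1-dicarboxylic acid (both C2 epimers)
Conditions: Pd(PPh3)4 (2 mol %), morpholine (6 equiv), THF, 0 °C; aq. NaHCO3 extraction, then NaHSO4 to pH 3, EtOAc
Reagents that add atoms: none
Why: Tsuji–Trost deallylation: Pd(PPh3)4 ionizes the allyl esters and morpholine captures the allyl group. In the amine-rich medium the product is the bis(ammonium) dicarboxylate, whose cyclopropane is no longer acceptor-activated, so ring opening is deferred until the free acid is liberated on work-up, after the catalyst has been removed.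

Step 8
Reactants: 10 (3R)-3-{(4S,5R)-5-[methoxy(methyl)carbamoyl]-2,2-dimethyl-1,3-dioxolan-4-yl}-2-vinylcyclopropane-1,1-dicarboxylic acid
Product: 11 (4S,5R)-4-{(4S,5R)-5-[methoxy(methyl)carbamoyl]-2,2-dimethyl-1,3-dioxolan-4-yl}-2-oxo-5-vinyltetrahydrofuran-3-carboxylic acid (C3 epimers; C3 is C11 of the target)
Conditions: Pd(PPh3)4 (5 mol %), THF, 40 °C
Reagents that add atoms: none
Why: The free malonic acid on C11 and the vinyl group on C6 make the cyclopropane of 10 a donor–acceptor system, which zerovalent palladium should ionize by backside attack at C6; the C6–C11 bond breaks with release of ring strain to an η3-allyl palladium cation and a malonic enolate that tautomerizes to a C11–H carboxylate. The carboxylate oxygen then adds to the internal allyl carbon C6 anti to the metal in a 5-exo closure that forms the γ-lactone ring (C6, C7, C11, C12, O); attack at the unsubstituted allyl end would need a seven-membered ring. The closest known reaction types are the thermal isomerization of 2-vinylcyclopropane-1,1-dicarboxylic acids to 2-oxo-5-vinyltetrahydrofuran-3-carboxylic acids and the opening of vinylcyclopropane-1,1-diesters by Pd(PPh3)4 to zwitterionic allyl complexes. Both C6 epimers of 10 give the same allyl complex after η3–η1–η3 interconversion, so the mixture converges. The one new stereocentre, C6, is controlled by the fixed C7 centre under thermodynamic conditions: the product is an allylic ester that Pd(PPh3)4 can re-ionize, so cis and trans lactones equilibrate and the trans isomer, with the vinyl group and the dioxolane on opposite faces, should dominate. The step needs internal over terminal attack (secured by ring size), trans over cis (secured by equilibration) and ring closure over β-hydride loss from C7 (favoured by the tethered carboxylate and the mild temperature). C7, C8 and C9 are not touched, and C11 stays epimeric, which is of no consequence because it becomes sp2 in step 11.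

Step 9
Reactants: 11 (4S,5R)-4-{(4S,5R)-5-[methoxy(methyl)carbamoyl]-2,2-dimethyl-1,3-dioxolan-4-yl}-2-oxo-5-vinyltetrahydrofuran-3-carboxylic acid
Product: 12 (4S,5R)-4-[(4S,5R)-5-acetyl-2,2-dimethyl-1,3-dioxolan-4-yl]-2-oxo-5-vinyltetrahydrofuran-3-carboxylic acid
Conditions: MeMgBr (3.5 equiv), THF, −78 → −20 °C; aq. citric acid
Reagents that add atoms: methylmagnesium bromide, C[Mg]Br
Why: Weinreb ketone synthesis; the first two equivalents of MeMgBr turn the 2-carboxy lactone into its magnesium enolate carboxylate, which shields C12, and the third adds to the amide to give a chelated tetrahedral intermediate that collapses only on acidic work-up. Acylation of the C11 enolate by C10 would need a trans-fused bicyclo[3.3.0] ring on the trans-dioxolane and is not expected.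

Step 10
Reactants: 12 (4S,5R)-4-[(4S,5R)-5-acetyl-2,2-dimethyl-1,3-dioxolan-4-yl]-2-oxo-5-vinyltetrahydrofuran-3-carboxylic acid
Product: 13 (4S,5R)-4-{(4S,5R)-5-[(2R)-2-hydroxybut-3-yn-2-yl]-2,2-dimethyl-1,3-dioxolan-4-yl}-2-oxo-5-vinyltetrahydrofuran-3-carboxylic acid
Conditions: HC≡CMgBr (5 equiv), THF, −78 → −30 °C; aq. citric acid
Reagents that add atoms: ethynylmagnesium bromide, C#C[Mg]Br
Why: Chelation-controlled (Cram chelate) addition of an alkynyl Grignard reagent to an α-alkoxy ketone: magnesium bridges the ketone oxygen and O9, and the alkyne should enter from the face opposite C8, which gives the 10R carbinol (10S in the target once C1 is a ketone). The lactone is again protected as its enolate carboxylate.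

Step 11
Reactants: 13 (4S,5R)-4-{(4S,5R)-5-[(2R)-2-hydroxybut-3-yn-2-yl]-2,2-dimethyl-1,3-dioxolan-4-yl}-2-oxo-5-vinyltetrahydrofuran-3-carboxylic acid
Product: 14 (4S,5R)-4-{(4S,5R)-5-[(2R)-2-hydroxybut-3-yn-2-yl]-2,2-dimethyl-1,3-dioxolan-4-yl}-3-methylidene-5-vinyldihydrofuran-2(3H)-one
Conditions: 37% aq. CH2O, Et2NH, THF, 0 °C → rt; then NaOAc, AcOH, 50 °C
Reagents that add atoms: formaldehyde, C=O
Why: Decarboxylative Mannich methylenation: aminomethylation at C11 by the iminium ion from formaldehyde and Et2NH, then loss of CO2 with expulsion of the amine gives C11=C13. The malonic C–H is by far the most acidic position, and without a copper salt the terminal alkyne does not enter a Mannich reaction.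

Step 12
Reactants: 15 methyl 2-(hydroxymethyl)acrylate
Product: 16 methyl 2-{[tert-butyl(diphenyl)silyl]oxymethyl}acrylate
Conditions: TBDPSCl, imidazole, CH2Cl2, 0 °C → rt
Reagents that add atoms: tert-butyl(chloro)diphenylsilane, CC(C)(C)[Si](Cl)(c1ccccc1)c1ccccc1
Why: Silylation of a primary allylic alcohol; this silyl group is chosen because it should survive the acid of step 16 and the selective desilylation of step 20.

Step 13
Reactants: 16 methyl 2-{[tert-butyl(diphenyl)silyl]oxymethyl}acrylate
Product: 17 2-{[tert-butyl(diphenyl)silyl]oxymethyl}acrylic acid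
Conditions: LiOH, THF/H2O, 0 °C; 1 M HCl to pH 3
Reagents that add atoms: lithium hydroxide, [Li+].[OH-]
Why: Saponification of a methyl ester; the silyl ether is stable to cold LiOH.

Step 14
Reactants: 17 2-{[tert-butyl(diphenyl)silyl]oxymethyl}acrylic acid; 14 (4S,5R)-4-{(4S,5R)-5-[(2R)-2-hydroxybut-3-yn-2-yl]-2,2-dimethyl-1,3-dioxolan-4-yl}-3-methylidene-5-vinyldihydrofuran-2(3H)-one
Product: 19 (4S,5R)-4-{(4S,5R)-5-[(2R)-6-{[tert-butyl(diphenyl)silyl]oxymethyl}-2-hydroxy-5-oxohept-6-en-3-yn-2-yl]-2,2-dimethyl-1,3-dioxolan-4-yl}-3-methylidene-5-vinyldihydrofuran-2(3H)-one, via acid chloride 18 (not isolated)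
Conditions: 17, (COCl)2, DMF (cat.), CH2Cl2, 0 °C → rt, evaporate; then 14, PdCl2(PPh3)2 (2 mol %), CuI (4 mol %), Et3N, THF, rt
Reagents that add atoms: none
Why: Acyl Sonogashira coupling: the acid chloride adds oxidatively to zerovalent palladium (formed from PdCl2(PPh3)2) and the copper acetylide of 14 transmetalates, so the C2–C3 bond forms at room temperature. The tertiary hydroxyl is not acylated without a nucleophilic catalyst, and the acid chloride has no α-hydrogen for ketene formation.

Step 15
Reactants: 19 (4S,5R)-4-{(4S,5R)-5-[(2R)-6-{[tert-butyl(diphenyl)silyl]oxymethyl}-2-hydroxy-5-oxohept-6-en-3-yn-2-yl]-2,2-dimethyl-1,3-dioxolan-4-yl}-3-methylidene-5-vinyldihydrofuran-2(3H)-one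
Product: 21 (4S,5R)-4-{(4S,5R)-5-[(2S)-5-(3-{[tert-butyl(diphenyl)silyl]oxy}prop-1-en-2-yl)-2-methyl-3-oxo-2,3-dihydrofuran-2-yl]-2,2-dimethyl-1,3-dioxolan-4-yl}-3-methylidene-5-vinyldihydrofuran-2(3H)-one, via hydroxy diketone 20 (not isolated)
Conditions: (p-CF3C6H4)3PAuCl (5 mol %), AgOTf (5 mol %), H2O (2 equiv), toluene, rt
Reagents that add atoms: water, O
Why: Gold-catalysed hydrative cyclization of a 4-hydroxy-2-ynone to a 3(2H)-furanone: the cationic monovalent gold complex from (p-CF3C6H4)3PAuCl and AgOTf activates the alkyne, water adds at C1 (β to the ketone), and the tertiary C10 hydroxyl of diketone 20 closes on C3 with loss of water. The electron-poor alkyne disfavours Meyer–Schuster ionization, and C10 keeps its configuration because its C–O bond is never broken.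

Step 16
Reactants: 21 (4S,5R)-4-{(4S,5R)-5-[(2S)-5-(3-{[tert-butyl(diphenyl)silyl]oxy}prop-1-en-2-yl)-2-methyl-3-oxo-2,3-dihydrofuran-2-yl]-2,2-dimethyl-1,3-dioxolan-4-yl}-3-methylidene-5-vinyldihydrofuran-2(3H)-one
Product: 22 (4R,5R)-4-{(1S,2R)-2-[(2S)-5-(3-{[tert-butyl(diphenyl)silyl]oxy}prop-1-en-2-yl)-2-methyl-3-oxo-2,3-dihydrofuran-2-yl]-1,2-dihydroxyethyl}-3-methylidene-5-vinyldihydrofuran-2(3H)-one
Conditions: TFA/H2O/CH2Cl2, 0 °C
Reagents that add atoms: none
Why: Acid hydrolysis of the isopropylidene acetal; the tert-butyldiphenylsilyl ether, the furanone and the lactone should tolerate cold aqueous trifluoroacetic acid.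

Step 17
Reactants: 22 (4R,5R)-4-{(1S,2R)-2-[(2S)-5-(3-{[tert-butyl(diphenyl)silyl]oxy}prop-1-en-2-yl)-2-methyl-3-oxo-2,3-dihydrofuran-2-yl]-1,2-dihydroxyethyl}-3-methylidene-5-vinyldihydrofuran-2(3H)-one
Product: 23 the 1-O-triethylsilyl ether of 22 (silyl on O8; O9–H free)
Conditions: TESCl (1.1 equiv), imidazole, CH2Cl2/DMF, −40 → −20 °C
Reagents that add atoms: chlorotriethylsilane, CC[Si](Cl)(CC)CC
Why: Regioselective silylation: O9 is neopentylic (next to quaternary C10) whereas O8 has a methine neighbour, so a small excess of TESCl at low temperature should go to O8. The crude diol is silylated at once, because free O8–H could translactonize onto C12.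

Step 18
Reactants: 23 the O8-triethylsilyl ether; 24 angelic acid, (2Z)-2-methylbut-2-enoic acid
Product: 26 the O9-angelate of 23 (O8 triethylsilyl, O9 (2Z)-2-methylbut-2-enoyl), via mixed anhydride 25 (not isolated)
Conditions: 24, 2,4,6-trichlorobenzoyl chloride, Et3N, toluene, rt; then 23, 75 °C
Reagents that add atoms: none
Why: Yamaguchi esterification through the preformed mixed anhydride, run without 4-dimethylaminopyridine because nucleophilic catalysts isomerize angelates to tiglates. Et3N in warm toluene should acylate the hindered O9 with retention of the Z geometry.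

Step 19
Reactants: 26 the O8-triethylsilyl O9-angelate diene
Product: 27 (6R,7S,8S,9R,10S,4Z)-9-angeloyloxy-15-[tert-butyl(diphenyl)silyl]oxy-8-(triethylsilyl)oxy-3,10-epoxy-1-oxogermacra-2,4,11(13)-trien-12,6-olide
Conditions: RuCl2(H2IMes)(=CH-C6H4-2-OiPr) (second-generation Hoveyda–Grubbs catalyst, 20 mol % in portions), 1,4-benzoquinone (20 mol %), toluene (1 mM), 100 °C
Reagents that add atoms: none
Why: Ring-closing metathesis: the catalyst loads on the monosubstituted vinyl group on C6, and the C5 alkylidene closes onto the 1,1-disubstituted C4 alkene with loss of ethylene. The Z geometry is the only one the oxygen-bridged ten-membered ring can hold, the α-methylene lactone and the angelate offer no productive ring size, and benzoquinone suppresses isomerization by ruthenium hydrides.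

Step 20
Reactants: 27 the bicyclic O8-triethylsilyl ether
Product: 28 (6R,7R,8S,9R,10S,4Z)-9-angeloyloxy-15-[tert-butyl(diphenyl)silyl]oxy-8-hydroxy-3,10-epoxy-1-oxogermacra-2,4,11(13)-trien-12,6-olide
Conditions: HF·pyridine, pyridine, THF, 0 °C
Reagents that add atoms: none
Why: Buffered HF·pyridine should remove the secondary triethylsilyl ether much faster than the primary tert-butyldiphenylsilyl ether; no basic reagent is used, so the lactone and the angelate stay in place.

Step 21
Reactants: 28 the bicyclic C8 alcohol
Product: 29 (6R,7S,8S,9R,10S,4Z)-9-angeloyloxy-15-[tert-butyl(diphenyl)silyl]oxy-8-methacryloyloxy-3,10-epoxy-1-oxogermacra-2,4,11(13)-trien-12,6-olide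
Conditions: methacrylic anhydride, Et3N, DMAP (cat.), CH2Cl2, −20 → 0 °C
Reagents that add atoms: methacrylic anhydride, C=C(C)C(=O)OC(=O)C(C)=C
Why: Acylation of the secondary C8 alcohol by the anhydride with catalytic 4-dimethylaminopyridine at low temperature; excess anhydride should make acylation faster than O9-to-O8 migration of the angelate.

Step 22
Reactants: 29 the C15 silyl ether of the target
Product: 30 CNP0359568.2, (6R,7S,8S,9R,10S,4Z)-9-angeloyloxy-15-hydroxy-8-methacryloyloxy-3,10-epoxy-1-oxogermacra-2,4,11(13)-trien-12,6-olide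
Conditions: HF·pyridine, THF, 0 °C → rt
Reagents that add atoms: none
Why: Si–O cleavage under acidic fluoride conditions should leave both enoate esters and the α-methylene lactone untouched, whereas basic fluoride sources could add to them.

## Compound list

1 | dimethyl (4R,5R)-2,2-dimethyl-1,3-dioxolane-4,5-dicarboxylate | COC(=O)[C@@H]1OC(C)(C)O[C@H]1C(=O)OC | starting material
2 | methyl (4R,5S)-5-(hydroxymethyl)-2,2-dimethyl-1,3-dioxolane-4-carboxylate | OC[C@@H]1OC(C)(C)O[C@H]1C(=O)OC | intermediate
3 | (4R,5S)-5-(hydroxymethyl)-N-methoxy-N,2,2-trimethyl-1,3-dioxolane-4-carboxamide | OC[C@@H]1OC(C)(C)O[C@H]1C(=O)N(C)OC | intermediate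
4 | (4R,5R)-5-formyl-N-methoxy-N,2,2-trimethyl-1,3-dioxolane-4-carboxamide | O=C[C@@H]1OC(C)(C)O[C@H]1C(=O)N(C)OC | intermediate
5 | diallyl malonate | C=CCOC(=O)CC(=O)OCC=C | starting material
6 | diallyl 2-{[(4S,5R)-5-[methoxy(methyl)carbamoyl]-2,2-dimethyl-1,3-dioxolan-4-yl]methylidene}malonate | C=CCOC(=O)C(=C[C@@H]1OC(C)(C)O[C@H]1C(=O)N(C)OC)C(=O)OCC=C | intermediate
7 | allyl bromide | C=CCBr | starting material
8 | 1-allyltetrahydrothiophenium bromide | C=CC[S+]1CCCC1.[Br-] | intermediate
9 | diallyl (3R)-3-{(4S,5R)-5-[methoxy(methyl)carbamoyl]-2,2-dimethyl-1,3-dioxolan-4-yl}-2-vinylcyclopropane-1,1-dicarboxylate (C2 epimers) | C=CC1[C@@H]([C@@H]2OC(C)(C)O[C@H]2C(=O)N(C)OC)C1(C(=O)OCC=C)C(=O)OCC=C | intermediate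
10 | (3R)-3-{(4S,5R)-5-[methoxy(methyl)carbamoyl]-2,2-dimethyl-1,3-dioxolan-4-yl}-2-vinylcyclopropane-1,1-dicarboxylic acid (C2 epimers) | C=CC1[C@@H]([C@@H]2OC(C)(C)O[C@H]2C(=O)N(C)OC)C1(C(=O)O)C(=O)O | intermediate
11 | (4S,5R)-4-{(4S,5R)-5-[methoxy(methyl)carbamoyl]-2,2-dimethyl-1,3-dioxolan-4-yl}-2-oxo-5-vinyltetrahydrofuran-3-carboxylic acid (C3 epimers) | C=C[C@H]1OC(=O)C(C(=O)O)[C@@H]1[C@@H]2OC(C)(C)O[C@H]2C(=O)N(C)OC | intermediate
12 | (4S,5R)-4-[(4S,5R)-5-acetyl-2,2-dimethyl-1,3-dioxolan-4-yl]-2-oxo-5-vinyltetrahydrofuran-3-carboxylic acid (C3 epimers) | C=C[C@H]1OC(=O)C(C(=O)O)[C@@H]1[C@@H]2OC(C)(C)O[C@H]2C(C)=O | intermediate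
13 | (4S,5R)-4-{(4S,5R)-5-[(2R)-2-hydroxybut-3-yn-2-yl]-2,2-dimethyl-1,3-dioxolan-4-yl}-2-oxo-5-vinyltetrahydrofuran-3-carboxylic acid (C3 epimers) | C=C[C@H]1OC(=O)C(C(=O)O)[C@@H]1[C@@H]2OC(C)(C)O[C@H]2[C@](C)(O)C#C | intermediate
14 | (4S,5R)-4-{(4S,5R)-5-[(2R)-2-hydroxybut-3-yn-2-yl]-2,2-dimethyl-1,3-dioxolan-4-yl}-3-methylidene-5-vinyldihydrofuran-2(3H)-one | C=C[C@H]1OC(=O)C(=C)[C@@H]1[C@@H]2OC(C)(C)O[C@H]2[C@](C)(O)C#C | intermediate
15 | methyl 2-(hydroxymethyl)acrylate | C=C(CO)C(=O)OC | starting material
16 | methyl 2-{[tert-butyl(diphenyl)silyl]oxymethyl}acrylate | C=C(CO[Si](c1ccccc1)(c1ccccc1)C(C)(C)C)C(=O)OC | intermediate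
17 | 2-{[tert-butyl(diphenyl)silyl]oxymethyl}acrylic acid | C=C(CO[Si](c1ccccc1)(c1ccccc1)C(C)(C)C)C(=O)O | intermediate
18 | 2-{[tert-butyl(diphenyl)silyl]oxymethyl}acryloyl chloride (not isolated) | C=C(CO[Si](c1ccccc1)(c1ccccc1)C(C)(C)C)C(=O)Cl | intermediate
19 | (4S,5R)-4-{(4S,5R)-5-[(2R)-6-{[tert-butyl(diphenyl)silyl]oxymethyl}-2-hydroxy-5-oxohept-6-en-3-yn-2-yl]-2,2-dimethyl-1,3-dioxolan-4-yl}-3-methylidene-5-vinyldihydrofuran-2(3H)-one | C=C[C@H]1OC(=O)C(=C)[C@@H]1[C@@H]2OC(C)(C)O[C@H]2[C@](C)(O)C#CC(=O)C(=C)CO[Si](c3ccccc3)(c3ccccc3)C(C)(C)C | intermediate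
20 | (4S,5R)-4-{(4S,5R)-5-[(2S)-6-{[tert-butyl(diphenyl)silyl]oxymethyl}-2-hydroxy-3,5-dioxohept-6-en-2-yl]-2,2-dimethyl-1,3-dioxolan-4-yl}-3-methylidene-5-vinyldihydrofuran-2(3H)-one (not isolated) | C=C[C@H]1OC(=O)C(=C)[C@@H]1[C@@H]2OC(C)(C)O[C@H]2[C@](C)(O)C(=O)CC(=O)C(=C)CO[Si](c3ccccc3)(c3ccccc3)C(C)(C)C | intermediate
21 | (4S,5R)-4-{(4S,5R)-5-[(2S)-5-(3-{[tert-butyl(diphenyl)silyl]oxy}prop-1-en-2-yl)-2-methyl-3-oxo-2,3-dihydrofuran-2-yl]-2,2-dimethyl-1,3-dioxolan-4-yl}-3-methylidene-5-vinyldihydrofuran-2(3H)-one | C=C[C@H]1OC(=O)C(=C)[C@@H]1[C@@H]2OC(C)(C)O[C@H]2[C@]3(C)OC(=CC3=O)C(=C)CO[Si](c4ccccc4)(c4ccccc4)C(C)(C)C | intermediate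
22 | (4R,5R)-4-{(1S,2R)-2-[(2S)-5-(3-{[tert-butyl(diphenyl)silyl]oxy}prop-1-en-2-yl)-2-methyl-3-oxo-2,3-dihydrofuran-2-yl]-1,2-dihydroxyethyl}-3-methylidene-5-vinyldihydrofuran-2(3H)-one | C=C[C@H]1OC(=O)C(=C)[C@@H]1[C@H](O)[C@@H](O)[C@]2(C)OC(=CC2=O)C(=C)CO[Si](c3ccccc3)(c3ccccc3)C(C)(C)C | intermediate
23 | O8-triethylsilyl ether of 22 (1S,2R side chain; O9–H free) | C=C[C@H]1OC(=O)C(=C)[C@@H]1[C@H](O[Si](CC)(CC)CC)[C@@H](O)[C@]2(C)OC(=CC2=O)C(=C)CO[Si](c3ccccc3)(c3ccccc3)C(C)(C)C | intermediate
24 | angelic acid, (2Z)-2-methylbut-2-enoic acid | C/C=C(/C)C(=O)O | starting material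
25 | (2Z)-2-methylbut-2-enoic 2,4,6-trichlorobenzoic anhydride (not isolated) | C/C=C(/C)C(=O)OC(=O)c1c(Cl)cc(Cl)cc1Cl | intermediate
26 | O8-triethylsilyl O9-angeloyl diene (metathesis substrate) | C=C[C@H]1OC(=O)C(=C)[C@@H]1[C@H](O[Si](CC)(CC)CC)[C@@H](OC(=O)/C(C)=C\C)[C@]2(C)OC(=CC2=O)C(=C)CO[Si](c3ccccc3)(c3ccccc3)C(C)(C)C | intermediate
27 | (6R,7S,8S,9R,10S,4Z)-9-angeloyloxy-15-[tert-butyl(diphenyl)silyl]oxy-8-(triethylsilyl)oxy-3,10-epoxy-1-oxogermacra-2,4,11(13)-trien-12,6-olide | CC[Si](CC)(CC)O[C@H]1[C@H]2C(=C)C(=O)O[C@@H]2/C=C(/CO[Si](c3ccccc3)(c3ccccc3)C(C)(C)C)C2=CC(=O)[C@@](C)(O2)[C@@H]1OC(=O)/C(C)=C\C | intermediate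
28 | (6R,7R,8S,9R,10S,4Z)-9-angeloyloxy-15-[tert-butyl(diphenyl)silyl]oxy-8-hydroxy-3,10-epoxy-1-oxogermacra-2,4,11(13)-trien-12,6-olide | O[C@H]1[C@H]2C(=C)C(=O)O[C@@H]2/C=C(/CO[Si](c3ccccc3)(c3ccccc3)C(C)(C)C)C2=CC(=O)[C@@](C)(O2)[C@@H]1OC(=O)/C(C)=C\C | intermediate
29 | (6R,7S,8S,9R,10S,4Z)-9-angeloyloxy-15-[tert-butyl(diphenyl)silyl]oxy-8-methacryloyloxy-3,10-epoxy-1-oxogermacra-2,4,11(13)-trien-12,6-olide | C=C(C)C(=O)O[C@H]1[C@H]2C(=C)C(=O)O[C@@H]2/C=C(/CO[Si](c3ccccc3)(c3ccccc3)C(C)(C)C)C2=CC(=O)[C@@](C)(O2)[C@@H]1OC(=O)/C(C)=C\C | intermediate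
30 | CNP0359568.2, (6R,7S,8S,9R,10S,4Z)-9-angeloyloxy-15-hydroxy-8-methacryloyloxy-3,10-epoxy-1-oxogermacra-2,4,11(13)-trien-12,6-olide | C=C(C)C(=O)O[C@H]1[C@H]2C(=C)C(=O)O[C@@H]2/C=C(/CO)C2=CC(=O)[C@@](C)(O2)[C@@H]1OC(=O)/C(C)=C\C | target

## Step count and least certain steps

Total: 22 steps. Longest linear sequence: 19 steps (1 to 30 through steps 1–4, 6–11 and 14–22). Steps 5, 12 and 13 prepare side reagents.

Step 8 (key step). What may go wrong: β-hydride loss from C7 in the allyl palladium intermediate, giving a conjugated diene instead of ring closure; slow ionization if the strong malonic acid converts the zerovalent palladium into a hydride; incomplete equilibration that leaves cis lactone. Fallback: metal-free strain release. Setting out from 10, heating in toluene at 80–90 °C should trigger the proton-assisted heterolysis that is typical of 2-vinylcyclopropane-1,1-dicarboxylic acids. This avoids any metal hydride pathway but has no control at C6, so it should give 11 together with its C6 epimer, the cis lactone acid F1. Continued heating is expected to equilibrate F1 with 11 through reversible ionization of the allylic C6–O bond, and residual F1 is separated. The route is rejoined at 11.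

Step 6. What may go wrong: poor or reversed facial selectivity at C7, because approach anti to the C8–O8 bond (the Felkin–Anh sense) would give the C7 epimer; γ-deprotonation of 6; sigmatropic rearrangement of the ring-deprotonated ylide. Fallback: catalyst-controlled cyclopropanation. Setting out from 4, Wittig olefination with Ph3P=CHCHO should give the (E)-enal F2. Diallyl 2-bromomalonate F3 is made from 5 with N-bromosuccinimide. F2 and F3, with (S)-α,α-diphenylprolinol trimethylsilyl ether and 2,6-lutidine, should undergo iminium-catalysed Michael addition at C7 followed by enamine alkylation at C6, the catalyst shielding the unwanted face of C7, to give the trans formylcyclopropane F4. Wittig methylenation (Ph3P=CH2) converts the formyl group into the vinyl group, and the route is rejoined at 9 as its trans epimer.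

Step 9. What may go wrong: attack of MeMgBr on the lactone carbonyl before the protective enolate has formed; precipitation of the magnesium carboxylate with incomplete conversion. Fallback: methylenation before the organometallic steps. Setting out from 11, the conditions of step 11 should give the α-methylene lactone amide F5. MeMgBr (1.2 equiv, THF, −78 °C) then relies on the higher reactivity of the chelating α-alkoxy Weinreb amide to give the methyl ketone F6. Addition of HC≡CMgBr in the presence of CeCl3 at −78 °C, again under O9 chelation, rejoins the route at 14; 12 and 13 are bypassed.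

Step 10. What may go wrong: weak chelation in THF with a polyanionic substrate, so that Felkin–Anh attack erodes or reverses the facial selectivity at C10; enolization of the methyl ketone. Fallback: inverted order of the two carbon nucleophiles. Setting out from 11, (trimethylsilyl)ethynylmagnesium bromide should give the silyl ynone acid F7. MeMgBr then adds to the ynone; if non-chelation attack prevails, the methyl group now takes the face that the alkyne would have taken wrongly, so the same bias gives the right C10 epimer, the silyl carbinol acid F8. K2CO3 in MeOH removes the silyl group and the route is rejoined at 13.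

Step 17. What may go wrong: silylation at O9 or at both hydroxyls, because the two secondary carbinols differ only in their neighbours; translactonization through free O8–H. Fallback: complementary acylation order, which can also use the other regioisomer. Setting out from 22, the O9-silyl regioisomer F9 is acylated at O8 with methacrylic anhydride to give the O8-methacrylate silyl ether F10. HF·pyridine frees O9 to give the hydroxy methacrylate F11, and Yamaguchi angeloylation with 25 gives the diester diene F12. Metathesis of F12 under the conditions of step 19, at high dilution to disfavour closure onto the methacrylate, rejoins the route at 29.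

Step 19. What may go wrong: the C5 ruthenium alkylidene fails to add to the hindered, electron-poor C4 alkene; dimerization through the vinyl groups; double-bond migration. Fallback: ring closure before diol differentiation. Setting out from 22, metathesis on the unencumbered diol, where hydrogen bonding can fold the chain, should give the bicyclic diol F13. Silylation of O8 as in step 17 gives the bicyclic mono-silyl ether F14, and Yamaguchi angeloylation with 25 rejoins the route at 27.

## Further compounds

F1 | step 8 | (4S,5S)-4-{(4S,5R)-5-[methoxy(methyl)carbamoyl]-2,2-dimethyl-1,3-dioxolan-4-yl}-2-oxo-5-vinyltetrahydrofuran-3-carboxylic acid (cis lactone, C6 epimer of 11) | C=C[C@@H]1OC(=O)C(C(=O)O)[C@@H]1[C@@H]2OC(C)(C)O[C@H]2C(=O)N(C)OC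
F2 | step 6 | (4R,5S)-N-methoxy-N,2,2-trimethyl-5-[(1E)-3-oxoprop-1-en-1-yl]-1,3-dioxolane-4-carboxamide | O=C/C=C/[C@@H]1OC(C)(C)O[C@H]1C(=O)N(C)OC
F3 | step 6 | diallyl 2-bromomalonate | C=CCOC(=O)C(Br)C(=O)OCC=C
F4 | step 6 | diallyl (2R,3R)-2-formyl-3-{(4S,5R)-5-[methoxy(methyl)carbamoyl]-2,2-dimethyl-1,3-dioxolan-4-yl}cyclopropane-1,1-dicarboxylate (trans) | O=C[C@@H]1[C@@H]([C@@H]2OC(C)(C)O[C@H]2C(=O)N(C)OC)C1(C(=O)OCC=C)C(=O)OCC=C
F5 | step 9 | (4R,5S)-N-methoxy-N,2,2-trimethyl-5-[(2R,3S)-4-methylidene-5-oxo-2-vinyltetrahydrofuran-3-yl]-1,3-dioxolane-4-carboxamide | C=C[C@H]1OC(=O)C(=C)[C@@H]1[C@@H]2OC(C)(C)O[C@H]2C(=O)N(C)OC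
F6 | step 9 | (4S,5R)-4-[(4S,5R)-5-acetyl-2,2-dimethyl-1,3-dioxolan-4-yl]-3-methylidene-5-vinyldihydrofuran-2(3H)-one | C=C[C@H]1OC(=O)C(=C)[C@@H]1[C@@H]2OC(C)(C)O[C@H]2C(C)=O
F7 | step 10 | (4S,5R)-4-{(4S,5R)-2,2-dimethyl-5-[3-(trimethylsilyl)prop-2-ynoyl]-1,3-dioxolan-4-yl}-2-oxo-5-vinyltetrahydrofuran-3-carboxylic acid | C=C[C@H]1OC(=O)C(C(=O)O)[C@@H]1[C@@H]2OC(C)(C)O[C@H]2C(=O)C#C[Si](C)(C)C
F8 | step 10 | (4S,5R)-4-{(4S,5R)-5-[(2R)-2-hydroxy-4-(trimethylsilyl)but-3-yn-2-yl]-2,2-dimethyl-1,3-dioxolan-4-yl}-2-oxo-5-vinyltetrahydrofuran-3-carboxylic acid | C=C[C@H]1OC(=O)C(C(=O)O)[C@@H]1[C@@H]2OC(C)(C)O[C@H]2[C@](C)(O)C#C[Si](C)(C)C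
F9 | step 17 | O9-triethylsilyl ether of 22 (O8–H free) | C=C[C@H]1OC(=O)C(=C)[C@@H]1[C@H](O)[C@@H](O[Si](CC)(CC)CC)[C@]2(C)OC(=CC2=O)C(=C)CO[Si](c3ccccc3)(c3ccccc3)C(C)(C)C
F10 | step 17 | O8-methacryloyl O9-triethylsilyl derivative of 22 | C=C[C@H]1OC(=O)C(=C)[C@@H]1[C@H](OC(=O)C(C)=C)[C@@H](O[Si](CC)(CC)CC)[C@]2(C)OC(=CC2=O)C(=C)CO[Si](c3ccccc3)(c3ccccc3)C(C)(C)C
F11 | step 17 | O8-methacrylate of 22 (O9–H free) | C=C[C@H]1OC(=O)C(=C)[C@@H]1[C@H](OC(=O)C(C)=C)[C@@H](O)[C@]2(C)OC(=CC2=O)C(=C)CO[Si](c3ccccc3)(c3ccccc3)C(C)(C)C
F12 | step 17 | O8-methacryloyl O9-angeloyl diene | C=C[C@H]1OC(=O)C(=C)[C@@H]1[C@H](OC(=O)C(C)=C)[C@@H](OC(=O)/C(C)=C\C)[C@]2(C)OC(=CC2=O)C(=C)CO[Si](c3ccccc3)(c3ccccc3)C(C)(C)C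
F13 | step 19 | (6R,7R,8S,9R,10S,4Z)-15-[tert-butyl(diphenyl)silyl]oxy-8,9-dihydroxy-3,10-epoxy-1-oxogermacra-2,4,11(13)-trien-12,6-olide | O[C@H]1[C@H]2C(=C)C(=O)O[C@@H]2/C=C(/CO[Si](c3ccccc3)(c3ccccc3)C(C)(C)C)C2=CC(=O)[C@@](C)(O2)[C@@H]1O
F14 | step 19 | (6R,7S,8S,9R,10S,4Z)-15-[tert-butyl(diphenyl)silyl]oxy-9-hydroxy-8-(triethylsilyl)oxy-3,10-epoxy-1-oxogermacra-2,4,11(13)-trien-12,6-olide | CC[Si](CC)(CC)O[C@H]1[C@H]2C(=C)C(=O)O[C@@H]2/C=C(/CO[Si](c3ccccc3)(c3ccccc3)C(C)(C)C)C2=CC(=O)[C@@](C)(O2)[C@@H]1O
A1 | alternative 1 | seco-dialdehyde (C8 and C9 formyl groups, saturated C11, C15 tert-butyldimethylsilyl ether) | O=C[C@H]1CC(=O)O[C@@H]1/C=C(/CO[Si](C)(C)C(C)(C)C)C2=CC(=O)[C@@](C)(O2)C=O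
A2 | alternative 1 | bicyclic 8,9-diol (saturated C11, C15 tert-butyldimethylsilyl ether) | O[C@H]1[C@H]2CC(=O)O[C@@H]2/C=C(/CO[Si](C)(C)C(C)(C)C)C2=CC(=O)[C@@](C)(O2)[C@@H]1O
A3 | alternative 2 | O8-triethylsilyl O9-angeloyl diene with C15 tert-butyldimethylsilyl ether | C=C[C@H]1OC(=O)C(=C)[C@@H]1[C@H](O[Si](CC)(CC)CC)[C@@H](OC(=O)/C(C)=C\C)[C@]2(C)OC(=CC2=O)C(=C)CO[Si](C)(C)C(C)(C)C
A4 | alternative 2 | bicyclic core with C8 triethylsilyl ether, C9 angelate and C15 tert-butyldimethylsilyl ether | CC[Si](CC)(CC)O[C@H]1[C@H]2C(=C)C(=O)O[C@@H]2/C=C(/CO[Si](C)(C)C(C)(C)C)C2=CC(=O)[C@@](C)(O2)[C@@H]1OC(=O)/C(C)=C\C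
A5 | alternative 3 | seco 5-iodofuranone with (Z)-alkenyl tributylstannane at C4, both esters in place | CCCC[Sn](CCCC)(CCCC)/C(CO[Si](C)(C)C(C)(C)C)=C\[C@H]1OC(=O)C(=C)[C@@H]1[C@H](OC(=O)C(C)=C)[C@@H](OC(=O)/C(C)=C\C)[C@]2(C)OC(I)=CC2=O
A6 | alternative 3 | target as its C15 tert-butyldimethylsilyl ether | C=C(C)C(=O)O[C@H]1[C@H]2C(=C)C(=O)O[C@@H]2/C=C(/CO[Si](C)(C)C(C)(C)C)C2=CC(=O)[C@@](C)(O2)[C@@H]1OC(=O)/C(C)=C\C
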